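**Plan**

- Numbering: eremophilane-type decalin, ring A = C1–C5 and C10, ring B = C5–C10, side chain C11–C13 on C7; β is the face of the C5 methyl group.
- Cuts: the C3 ester C–O bond (trienoic acid); C7=C11 and C11–C13 (aldol unit plus cuprate methyl) and C9–O; C3–C4 of ring A; the two cycloaddition bonds C5–C6 and C9–C10 of ring B.
- Forward: ring B first, by Diels–Alder reaction of a 2-silyloxybutadiene with an (E)-2-methyl enal; ring A second, by reductive ketyl–olefin closure of C3–C4; then the C4 methyl, the C7 alkylidene, the C9 hydroxyl and the C3 ester.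
- Enabling feature: C3 (oxygen) and C4 (methyl) are adjacent trans-diequatorial carbons of ring A beside quaternary C5, so the C3–C4 bond can join an aldehyde-derived carbon to the β-carbon of a vinyl sulfone carried by C5.
- Stereochemistry: C5/C10 from the catalyst face and the E-enal (trans arms); C3/C4 from the chair transition state of the ring closure; C9 from α-face hydroxylation opposite the axial C5 methyl; C7=C11 from a vinylogous thioester with sulfur syn to the carbonyl and cuprate substitution with retention.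

Key step: step 6

Assumption: the facial sense of the oxazaborolidinium-catalysed cycloaddition follows the accepted model for 2-substituted enals (boron-bound s-trans enal, one face covered by an aryl group), which calls for the R catalyst; its antipode serves equally if the sense proves opposite.

**Route**

Step 1
Reactants: 1 but-3-en-2-one
Product: 2 2-(triisopropylsilyloxy)buta-1,3-diene
Conditions: iPr3SiOTf, Et3N, CH2Cl2, 0 °C → rt
Reagents that add atoms: triisopropylsilyl trifluoromethanesulfonate, CC(C)[Si](OS(=O)(=O)C(F)(F)F)(C(C)C)C(C)C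
Why: Soft enolisation and O-silylation of the methyl ketone (silyl triflate with an amine base) should give the cross-conjugated 2-silyloxy diene.

Step 2
Reactants: 3 methyl 4-oxobutanoate; 4 2-(triphenylphosphoranylidene)propanal
Product: 5 methyl (E)-5-methyl-6-oxohex-4-enoate
Conditions: toluene, 80 °C
Reagents that add atoms: none
Why: Wittig olefination with a stabilised formyl ylide should give the trisubstituted enal with E geometry (formyl trans to the chain).

Step 3
Reactants: 2 2-(triisopropylsilyloxy)buta-1,3-diene; 5 methyl (E)-5-methyl-6-oxohex-4-enoate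
Product: 6 methyl 3-[(1S,6S)-6-formyl-6-methyl-3-(triisopropylsilyloxy)cyclohex-3-en-1-yl]propanoate (ring B; formyl on C5 trans to the ester arm on C10)
Conditions: (R)-1-(2-methylphenyl)-3,3-diphenyl-tetrahydropyrrolo[1,2-c][1,3,2]oxazaborolium triflimide, [C24H25BNO][N(SO2CF3)2] (20 mol%), CH2Cl2, −78 → −20 °C
Reagents that add atoms: none
Why: Enantioselective Diels–Alder reaction under chiral oxazaborolidinium catalysis, in which the 2-silyloxy diene places the C8 oxygen 1,4 to the quaternary carbon, suprafacial addition to the E-enal makes the C5 formyl and C10 arm trans, and the catalyst should expose the Si face of the enal α-carbon to set both centres absolutely.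

Step 4
Reactants: 6 ring B aldehyde; 7 diethyl (phenylsulfonylmethyl)phosphonate
Product: 8 methyl 3-[(1S,6S)-6-methyl-6-[(E)-2-(phenylsulfonyl)ethenyl]-3-(triisopropylsilyloxy)cyclohex-3-en-1-yl]propanoate
Conditions: NaH, THF, 0 °C → rt
Reagents that add atoms: none
Why: Horner–Wadsworth–Emmons olefination of the non-enolisable neopentyl aldehyde with the sulfonyl-stabilised phosphonate should give the E vinyl sulfone.

Step 5
Reactants: 8 vinyl sulfone ester
Product: 9 3-[(1S,6S)-6-methyl-6-[(E)-2-(phenylsulfonyl)ethenyl]-3-(triisopropylsilyloxy)cyclohex-3-en-1-yl]propanal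
Conditions: iBu2AlH (1.1 equiv), CH2Cl2, −78 °C; MeOH, then aq. KNaC4H4O6
Reagents that add atoms: none
Why: Partial reduction of a methyl ester by iBu2AlH at low temperature stops at the aluminium hemiacetal and releases the aldehyde on work-up, while the vinyl sulfone and silyl enol ether are inert.

Step 6
Reactants: 9 aldehyde with C5 vinyl sulfone and C8 silyl enol ether
Product: 10 3α-hydroxy-5β-methyl-4β-(phenylsulfonylmethyl)-8-(triisopropylsilyloxy)-trans-decal-7-ene (10α-H)
Conditions: SmI2 (samarium diiodide, 3 equiv), MeOH, THF, 0 °C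
Reagents that add atoms: none
Why: Single-electron transfer from divalent samarium to the aldehyde gives the C3 ketyl, which adds to C4, the β-carbon of the vinyl sulfone; a second electron transfer turns the α-sulfonyl radical into the carbanion, which methanol protonates. The closest known reaction type is the samarium diiodide ketyl–olefin reductive cyclisation onto α,β-unsaturated esters and sulfones. Ring A closes in the 6-exo-trig mode through a chair transition state trans-fused to the preformed ring B. C3 is controlled by the equatorial placement of the bulky samarium-bound oxygen, and C4 by the equatorial orientation of the alkene terminus anti to that oxygen, which leaves the sulfonylmethyl group cis to the axial C5 methyl. The step needs chemoselective reduction of the aldehyde beside the masked C8 ketone and a cyclisation that outruns simple reduction or pinacol coupling; the silyl enol ether is inert to SmI2, the electron-poor sulfonyl alkene is a fast ketyl trap, and the trans C5/C10 arms fixed by the cycloaddition leave only C3 and C4 to be set.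

Step 7
Reactants: 10 hydroxy sulfone
Product: 11 3α-hydroxy-4β,5β-dimethyl-8-(triisopropylsilyloxy)-trans-decal-7-ene
Conditions: Na(Hg), Na2HPO4, MeOH/THF, −20 °C
Reagents that add atoms: none
Why: Reductive desulfonylation of an alkyl phenyl sulfone by electron transfer should leave the C4 methyl, with no β-leaving group available for elimination and C4 untouched.

Step 8
Reactants: 11 alcohol
Product: 12 3α-(4-methoxybenzyloxy)-4β,5β-dimethyl-8-(triisopropylsilyloxy)-trans-decal-7-ene
Conditions: NaH, 4-methoxybenzyl chloride, Bu4NI (cat.), DMF, 0 °C → rt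
Reagents that add atoms: 4-methoxybenzyl chloride, COc1ccc(CCl)cc1
Why: Williamson etherification of the equatorial secondary alkoxide gives a C3 protecting group orthogonal to the silyl groups used later.

Step 9
Reactants: 12 silyl enol ether; 13 (tert-butyldimethylsilyloxy)acetaldehyde
Product: 14 7-[2-(tert-butyldimethylsilyloxy)-1-hydroxyethyl]-3α-(4-methoxybenzyloxy)-4β,5β-dimethyl-trans-decalin-8-one (mixture at C7 and C11)
Conditions: BF3·OEt2, CH2Cl2, −78 °C; aq. NaHCO3
Reagents that add atoms: none
Why: Mukaiyama aldol addition in which the enol ether inherited from the cycloaddition makes C7 the only nucleophilic site; the new centres at C7 and C11 form as a mixture that is of no consequence because both become sp2 in the next steps.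

Step 10
Reactants: 14 aldol
Product: 16 (7(11)E)-7-[2-(tert-butyldimethylsilyloxy)ethylidene]-3α-(4-methoxybenzyloxy)-4β,5β-dimethyl-trans-decalin-8-one, via C11 mesylate 15 (not isolated)
Conditions: MsCl, Et3N, CH2Cl2, 0 °C; then DBU, 0 °C → rt
Reagents that add atoms: none
Why: Mesylation followed by E1cB elimination should give the thermodynamically preferred E alkylidene ketone, with the silyloxymethyl group anti to the C8 carbonyl.

Step 11
Reactants: 16 E-enone
Product: 19 (7(11)Z)-7-[2-(tert-butyldimethylsilyloxy)-1-(phenylthio)ethylidene]-3α-(4-methoxybenzyloxy)-4β,5β-dimethyl-trans-decalin-8-one (sulfur syn to the C8 carbonyl), via β-phenylthio ketone 17 (not isolated), via α-chloro sulfide 18 (not isolated)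
Conditions: PhSH, Et3N (cat.), CH2Cl2, 0 °C → rt; then N-chlorosuccinimide, 0 °C; then Et3N, rt
Reagents that add atoms: thiophenol, Sc1ccccc1
Why: Oxidative β-sulfenylation of an enone (thia-Michael addition, chlorination at the sulfur-bearing carbon, loss of HCl toward the acidic C7–H) gives a regiodefined vinylogous thioester that should settle with sulfur syn to the carbonyl oxygen (1,5 S···O contact, silyloxymethyl kept away from the carbonyl), the isomers being interconvertible by reversible thiolate addition.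

Step 12
Reactants: 19 vinylogous thioester
Product: 20 (7(11)E)-7-[1-(tert-butyldimethylsilyloxy)propan-2-ylidene]-3α-(4-methoxybenzyloxy)-4β,5β-dimethyl-trans-decalin-8-one (C13 methyl syn to the C8 carbonyl)
Conditions: Me2CuLi (from MeLi and CuI), Et2O, −78 → −40 °C; aq. NH4Cl
Reagents that add atoms: lithium dimethylcuprate, [Li+].C[Cu-]C (made from methyllithium, [Li]C, and CuI)
Why: Cuprate addition–elimination on a β-arylthio enone replaces sulfur by methyl with retention of the double-bond geometry, so the methyl takes the position syn to the carbonyl.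

Step 13
Reactants: 20 alkylidene ketone
Product: 22 9α-hydroxy-(7(11)E)-7-[1-(tert-butyldimethylsilyloxy)propan-2-ylidene]-3α-(4-methoxybenzyloxy)-4β,5β-dimethyl-trans-decalin-8-one, via potassium dienolate 21 (not isolated)
Conditions: KN(SiMe3)2, THF, −78 °C; then 2-(phenylsulfonyl)-3-phenyloxaziridine, −78 °C; aq. NH4Cl
Reagents that add atoms: 2-(phenylsulfonyl)-3-phenyloxaziridine, O=S(=O)(c1ccccc1)N1OC1c1ccccc1
Why: Kinetic α′-deprotonation at C9 (C7 carries no hydrogen) and enolate hydroxylation by the N-sulfonyloxaziridine (Davis oxidation) should occur on the α face, opposite the syn-axial C5 methyl, giving the equatorial 9α-hydroxyl, which is also the more stable epimer.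

Step 14
Reactants: 22 α-hydroxy ketone
Product: 23 9α-triethylsilyl ether of 22
Conditions: Et3SiOTf, 2,6-lutidine, CH2Cl2, −78 °C
Reagents that add atoms: triethylsilyl trifluoromethanesulfonate, CC[Si](CC)(CC)OS(=O)(=O)C(F)(F)F
Why: Silylation of the secondary alcohol with a silyl triflate and a hindered base protects C9–OH so that C3–OH can be acylated alone.

Step 15
Reactants: 23 bis-silyl 4-methoxybenzyl ether
Product: 24 3α-hydroxy-9α-(triethylsilyloxy)-(7(11)E)-7-[1-(tert-butyldimethylsilyloxy)propan-2-ylidene]-4β,5β-dimethyl-trans-decalin-8-one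
Conditions: DDQ, CH2Cl2/pH 7 phosphate buffer, 0 °C
Reagents that add atoms: none
Why: Oxidative cleavage of the 4-methoxybenzyl ether by DDQ frees C3–OH and leaves the silyl ethers and the enone untouched.

Step 16
Reactants: 25 (E)-non-3-en-2-one; 26 triethyl 4-phosphonocrotonate
Product: 27 ethyl (2E,4E,6E)-5-methyldodeca-2,4,6-trienoate
Conditions: LiN(SiMe3)2, THF, −78 → 0 °C
Reagents that add atoms: none
Why: Vinylogous Horner–Wadsworth–Emmons olefination of the methyl ketone should favour the 4E isomer (alkenyl group anti to the chain), the 6E and 2E bonds coming unchanged from the reagents; any 4Z isomer is removed by chromatography or iodine equilibration.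

Step 17
Reactants: 27 ethyl trienoate
Product: 28 (2E,4E,6E)-5-methyldodeca-2,4,6-trienoic acid
Conditions: LiOH, THF/MeOH/H2O, rt; then 1 M HCl
Reagents that add atoms: lithium hydroxide, [Li+].[OH-]
Why: Saponification of the ethyl ester by acyl substitution does not touch the triene geometry.

Step 18
Reactants: 24 C3 alcohol; 28 trienoic acid
Product: 30 3α-[(2E,4E,6E)-5-methyldodeca-2,4,6-trienoyloxy] derivative of 24 (9α-OSiEt3 and 12-OSiMe2tBu retained), via mixed anhydride 29 (not isolated)
Conditions: 2,4,6-trichlorobenzoyl chloride, Et3N, THF, rt; then 24, DMAP, toluene, rt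
Reagents that add atoms: none
Why: Yamaguchi esterification through the mixed aryl anhydride and DMAP acyl transfer should acylate the hindered equatorial C3 alcohol with retention at C3.

Step 19
Reactants: 30 bis-silyl ester
Product: 31 CNP0226738.2, 9α,12-dihydroxy-8-oxo-eremophil-7(11)E-en-3α-yl (2E,4E,6E)-5-methyldodeca-2,4,6-trienoate (4β,5β-dimethyl, 10α-H)
Conditions: HF·pyridine, pyridine, THF, 0 °C → rt
Reagents that add atoms: none
Why: Buffered fluoride-mediated desilylation removes both silyl ethers without affecting the trienoate, the enone or the α-hydroxy ketone.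

**Compound list**

1 | but-3-en-2-one | CC(=O)C=C | starting material
2 | 2-(triisopropylsilyloxy)buta-1,3-diene | C=CC(=C)O[Si](C(C)C)(C(C)C)C(C)C | intermediate
3 | methyl 4-oxobutanoate | COC(=O)CCC=O | starting material
4 | 2-(triphenylphosphoranylidene)propanal | CC(C=O)=P(c1ccccc1)(c1ccccc1)c1ccccc1 | starting material
5 | methyl (E)-5-methyl-6-oxohex-4-enoate | COC(=O)CC/C=C(\C)C=O | intermediate
6 | methyl 3-[(1S,6S)-6-formyl-6-methyl-3-(triisopropylsilyloxy)cyclohex-3-en-1-yl]propanoate | COC(=O)CC[C@H]1CC(O[Si](C(C)C)(C(C)C)C(C)C)=CC[C@]1(C)C=O | intermediate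
7 | diethyl (phenylsulfonylmethyl)phosphonate | CCOP(=O)(CS(=O)(=O)c1ccccc1)OCC | starting material
8 | methyl 3-[(1S,6S)-6-methyl-6-[(E)-2-(phenylsulfonyl)ethenyl]-3-(triisopropylsilyloxy)cyclohex-3-en-1-yl]propanoate | COC(=O)CC[C@H]1CC(O[Si](C(C)C)(C(C)C)C(C)C)=CC[C@]1(C)/C=C/S(=O)(=O)c1ccccc1 | intermediate
9 | 3-[(1S,6S)-6-methyl-6-[(E)-2-(phenylsulfonyl)ethenyl]-3-(triisopropylsilyloxy)cyclohex-3-en-1-yl]propanal | O=CCC[C@H]1CC(O[Si](C(C)C)(C(C)C)C(C)C)=CC[C@]1(C)/C=C/S(=O)(=O)c1ccccc1 | intermediate
10 | 3α-hydroxy-5β-methyl-4β-(phenylsulfonylmethyl)-8-(triisopropylsilyloxy)-trans-decal-7-ene | O[C@@H]1CC[C@H]2CC(O[Si](C(C)C)(C(C)C)C(C)C)=CC[C@]2(C)[C@H]1CS(=O)(=O)c1ccccc1 | intermediate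
11 | 3α-hydroxy-4β,5β-dimethyl-8-(triisopropylsilyloxy)-trans-decal-7-ene | O[C@@H]1CC[C@H]2CC(O[Si](C(C)C)(C(C)C)C(C)C)=CC[C@]2(C)[C@H]1C | intermediate
12 | 3α-(4-methoxybenzyloxy)-4β,5β-dimethyl-8-(triisopropylsilyloxy)-trans-decal-7-ene | COc1ccc(cc1)CO[C@@H]1CC[C@H]2CC(O[Si](C(C)C)(C(C)C)C(C)C)=CC[C@]2(C)[C@H]1C | intermediate
13 | (tert-butyldimethylsilyloxy)acetaldehyde | CC(C)(C)[Si](C)(C)OCC=O | starting material
14 | 7-[2-(tert-butyldimethylsilyloxy)-1-hydroxyethyl]-3α-(4-methoxybenzyloxy)-4β,5β-dimethyl-trans-decalin-8-one (mixture at C7, C11) | COc1ccc(cc1)CO[C@@H]1CC[C@H]2CC(=O)C(C(O)CO[Si](C)(C)C(C)(C)C)C[C@]2(C)[C@H]1C | intermediate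
15 | C11 methanesulfonate of 14 | COc1ccc(cc1)CO[C@@H]1CC[C@H]2CC(=O)C(C(OS(C)(=O)=O)CO[Si](C)(C)C(C)(C)C)C[C@]2(C)[C@H]1C | intermediate (not isolated)
16 | (7(11)E)-7-[2-(tert-butyldimethylsilyloxy)ethylidene]-3α-(4-methoxybenzyloxy)-4β,5β-dimethyl-trans-decalin-8-one | COc1ccc(cc1)CO[C@@H]1CC[C@H]2CC(=O)/C(=C/CO[Si](C)(C)C(C)(C)C)C[C@]2(C)[C@H]1C | intermediate
17 | 7-[2-(tert-butyldimethylsilyloxy)-1-(phenylthio)ethyl]-3α-(4-methoxybenzyloxy)-4β,5β-dimethyl-trans-decalin-8-one | COc1ccc(cc1)CO[C@@H]1CC[C@H]2CC(=O)C(C(Sc3ccccc3)CO[Si](C)(C)C(C)(C)C)C[C@]2(C)[C@H]1C | intermediate (not isolated)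
18 | 7-[2-(tert-butyldimethylsilyloxy)-1-chloro-1-(phenylthio)ethyl]-3α-(4-methoxybenzyloxy)-4β,5β-dimethyl-trans-decalin-8-one | COc1ccc(cc1)CO[C@@H]1CC[C@H]2CC(=O)C(C(Cl)(Sc3ccccc3)CO[Si](C)(C)C(C)(C)C)C[C@]2(C)[C@H]1C | intermediate (not isolated)
19 | (7(11)Z)-7-[2-(tert-butyldimethylsilyloxy)-1-(phenylthio)ethylidene]-3α-(4-methoxybenzyloxy)-4β,5β-dimethyl-trans-decalin-8-one | COc1ccc(cc1)CO[C@@H]1CC[C@H]2CC(=O)/C(=C(\Sc3ccccc3)CO[Si](C)(C)C(C)(C)C)C[C@]2(C)[C@H]1C | intermediate
20 | (7(11)E)-7-[1-(tert-butyldimethylsilyloxy)propan-2-ylidene]-3α-(4-methoxybenzyloxy)-4β,5β-dimethyl-trans-decalin-8-one | COc1ccc(cc1)CO[C@@H]1CC[C@H]2CC(=O)/C(=C(\C)CO[Si](C)(C)C(C)(C)C)C[C@]2(C)[C@H]1C | intermediate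
21 | potassium C8(O),C9-dienolate of 20 | COc1ccc(cc1)CO[C@@H]1CC[C@H]2C=C([O-])/C(=C(\C)CO[Si](C)(C)C(C)(C)C)C[C@]2(C)[C@H]1C.[K+] | intermediate (not isolated)
22 | 9α-hydroxy derivative of 20 | COc1ccc(cc1)CO[C@@H]1CC[C@H]2[C@H](O)C(=O)/C(=C(\C)CO[Si](C)(C)C(C)(C)C)C[C@]2(C)[C@H]1C | intermediate
23 | 9α-triethylsilyl ether of 22 | COc1ccc(cc1)CO[C@@H]1CC[C@H]2[C@H](O[Si](CC)(CC)CC)C(=O)/C(=C(\C)CO[Si](C)(C)C(C)(C)C)C[C@]2(C)[C@H]1C | intermediate
24 | 3α-hydroxy-9α-(triethylsilyloxy)-(7(11)E)-7-[1-(tert-butyldimethylsilyloxy)propan-2-ylidene]-4β,5β-dimethyl-trans-decalin-8-one | O[C@@H]1CC[C@H]2[C@H](O[Si](CC)(CC)CC)C(=O)/C(=C(\C)CO[Si](C)(C)C(C)(C)C)C[C@]2(C)[C@H]1C | intermediate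
25 | (E)-non-3-en-2-one | CCCCC/C=C/C(C)=O | starting material
26 | triethyl 4-phosphonocrotonate | CCOC(=O)/C=C/CP(=O)(OCC)OCC | starting material
27 | ethyl (2E,4E,6E)-5-methyldodeca-2,4,6-trienoate | CCCCC/C=C/C(C)=C/C=C/C(=O)OCC | intermediate
28 | (2E,4E,6E)-5-methyldodeca-2,4,6-trienoic acid | CCCCC/C=C/C(C)=C/C=C/C(=O)O | intermediate
29 | (2E,4E,6E)-5-methyldodeca-2,4,6-trienoic 2,4,6-trichlorobenzoic anhydride | CCCCC/C=C/C(C)=C/C=C/C(=O)OC(=O)c1c(Cl)cc(Cl)cc1Cl | intermediate (not isolated)
30 | 3α-trienoate of 24 (9α-OSiEt3, 12-OSiMe2tBu) | CCCCC/C=C/C(C)=C/C=C/C(=O)O[C@@H]1CC[C@H]2[C@H](O[Si](CC)(CC)CC)C(=O)/C(=C(\C)CO[Si](C)(C)C(C)(C)C)C[C@]2(C)[C@H]1C | intermediate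
31 | CNP0226738.2 | CCCCC/C=C/C(C)=C/C=C/C(=O)O[C@@H]1CC[C@H]2[C@H](O)C(=O)/C(=C(\C)CO)C[C@]2(C)[C@H]1C | target

**Count and risks**

Total: 19 steps. Longest linear sequence: 16 steps (steps 2–15, 18 and 19, from methyl 4-oxobutanoate).

Step 11 (control of the C7=C11 geometry). The vinylogous thioester may form as a mixture of double-bond isomers that does not settle on the sulfur-syn isomer, or HCl may be lost toward C12; either would erode the geometry delivered by the cuprate step. The fallback sets out from 12. A BF3·OEt2-mediated Mukaiyama aldol addition of 12 to 1-(tert-butyldimethylsilyloxy)propan-2-one gives the tertiary aldol F5. Dehydration (SOCl2, pyridine, 0 °C) then gives 20 together with its 7(11)Z isomer F6. The two are separated by chromatography, and F6 is re-equilibrated (catalytic I2, light) and recycled. The route is rejoined at 20.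

Step 3 (cycloaddition). The trisubstituted enal may react slowly, so that protodesilylation of the diene or open-chain Mukaiyama–Michael addition competes, and facial selectivity may be incomplete. The fallback sets out from 2 and 5. An Me2AlCl-promoted cycloaddition (CH2Cl2, −78 °C) gives the racemic trans adduct F1. Condensation with (1R,2R)-N,N'-dimethyl-1,2-diphenylethane-1,2-diamine (MgSO4, Et2O) gives the imidazolidine F2 of the wanted enantiomer and the diastereomeric imidazolidine F3, which are separated by chromatography or crystallisation. Hydrolysis of F2 on wet silica or with dilute aqueous citric acid returns the route to 6.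

Step 6 (ring A closure). Simple reduction of the aldehyde or pinacol coupling may outrun cyclisation, or closure may proceed partly through the conformer that places the sulfonylmethyl group axial. The fallback sets out from 9 and forms the same C3–C4 bond by polar umpolung. A carbene-catalysed intramolecular Stetter addition (3-benzyl-5-(2-hydroxyethyl)-4-methylthiazolium chloride, Et3N, dioxane, 70 °C) gives the 3-keto sulfone F4, in which C4 can equilibrate to the equatorial epimer. Dissolving-metal reduction (Li, liquid NH3, THF, t-BuOH, −78 °C) then gives the equatorial 3α-alcohol and cleaves the sulfone, either directly or through the 4-methylene ketone formed by loss of sulfinate. Hydride reagents are avoided because the syn-axial C5 methyl would steer them to the axial alcohol. The route is rejoined at 11.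

**Further compounds**

F1 | step 3 | racemic trans cycloadduct (6 and its enantiomer) | COC(=O)CC[C@H]1CC(O[Si](C(C)C)(C(C)C)C(C)C)=CC[C@]1(C)C=O.COC(=O)CC[C@@H]1CC(O[Si](C(C)C)(C(C)C)C(C)C)=CC[C@@]1(C)C=O
F2 | step 3 | (4R,5R)-1,3-dimethyl-4,5-diphenylimidazolidine aminal of 6 | COC(=O)CC[C@H]1CC(O[Si](C(C)C)(C(C)C)C(C)C)=CC[C@]1(C)C1N(C)[C@H](c2ccccc2)[C@@H](c2ccccc2)N1C
F3 | step 3 | (4R,5R)-1,3-dimethyl-4,5-diphenylimidazolidine aminal of the enantiomer of 6 | COC(=O)CC[C@@H]1CC(O[Si](C(C)C)(C(C)C)C(C)C)=CC[C@@]1(C)C1N(C)[C@H](c2ccccc2)[C@@H](c2ccccc2)N1C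
F4 | step 6 | 5β-methyl-4β-(phenylsulfonylmethyl)-8-(triisopropylsilyloxy)-trans-decal-7-en-3-one | O=C1CC[C@H]2CC(O[Si](C(C)C)(C(C)C)C(C)C)=CC[C@]2(C)[C@H]1CS(=O)(=O)c1ccccc1
F5 | step 11 | 7-[1-(tert-butyldimethylsilyloxy)-2-hydroxypropan-2-yl]-3α-(4-methoxybenzyloxy)-4β,5β-dimethyl-trans-decalin-8-one | COc1ccc(cc1)CO[C@@H]1CC[C@H]2CC(=O)C(C(C)(O)CO[Si](C)(C)C(C)(C)C)C[C@]2(C)[C@H]1C
F6 | step 11 | 7(11)Z isomer of 20 | COc1ccc(cc1)CO[C@@H]1CC[C@H]2CC(=O)/C(=C(/C)CO[Si](C)(C)C(C)(C)C)C[C@]2(C)[C@H]1C
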